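**Retrosynthetic overview**

1. The plan rests on the cyclohexene ring C1–C6: its C3=C4 double bond lies between C2 (Cl) and C5 (OH), which are cis to each other and to the exocyclic C7 on C1, while the oxygens on C1 and C6 are cis on the opposite face. This is the substitution pattern of a formyl-endo [4+2] adduct of an E,E-1,4-dioxygenated diene and a Z-1,2-dioxygenated enal.
2. Target 14 ⇐ 1β,2β-vinyl epoxide 12 (anti opening by HCl at allylic C2) ⇐ trans-C1/C2 diol 11 (Mitsunobu closure, O5 silylated) ⇐ diacetate 9.
3. 9 ⇐ aldehyde 7 by borohydride reduction, with the tertiary benzoate moving from O1 to the new O7.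
4. 7 ⇐ diene 6 + enal 5 by a catalytic asymmetric Diels–Alder reaction that forms C1–C2 and C5–C6 and closes the only ring with all four stereocentres.
5. 5 ⇐ 2-(benzoyloxy)malonaldehyde 4 ⇐ double ozonolysis of penta-1,4-dien-3-yl benzoate 3.

Key step: step 4

Convention: C1 is the ring carbon bearing C7, then C2, C3=C4, C5, C6 round the ring. With C1→C6 drawn clockwise, β is the face toward the viewer and α the face away. The target is 1β-OH, 1α-CH2OBz, 2α-Cl, 5α-OH, 6β-OBz, which is (1R,2R,5S,6R) in this numbering.

Assumption: the facial sense of the catalyst is taken from the formyl C–H···O binding model known for 2-bromoacrolein, which assigns the required Cα-Re addition to the (S)-configured catalyst. This must be confirmed on the first adduct; the (R)-catalyst would give the antipode by the same chemistry.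

**Step 1**
Reactants: 1 penta-1,4-dien-3-ol; 2 benzoyl chloride
Product: 3 penta-1,4-dien-3-yl benzoate
Conditions: pyridine, 4-(dimethylamino)pyridine (cat.), CH2Cl2, 0 °C → rt
Reagents that add atoms: none
Why: Base-mediated O-acylation of a secondary alcohol with an acid chloride; no stereocentre is involved.

**Step 2**
Reactants: 3 penta-1,4-dien-3-yl benzoate
Product: 4 2-(benzoyloxy)malonaldehyde (present mainly as its enol, 2-(benzoyloxy)-3-hydroxyacrylaldehyde)
Conditions: O3, CH2Cl2, –78 °C; then PPh3, –78 °C → rt; used crude
Reagents that add atoms: ozone, [O-][O+]=O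
Why: Twofold ozonolysis of the two terminal vinyl groups with reductive cleavage of the ozonides should release the 1,3-dialdehyde under neutral conditions that spare the benzoate and the sensitive vinylogous acid.

**Step 3**
Reactants: 4 2-(benzoyloxy)malonaldehyde; 2 benzoyl chloride
Product: 5 (Z)-2,3-bis(benzoyloxy)acrylaldehyde (β-benzoate trans to CHO, cis to the α-benzoate)
Conditions: pyridine, CH2Cl2, –20 → 0 °C
Reagents that add atoms: none
Why: O-acylation of the malonaldehyde enol gives the β-acyloxy enal, and reversible conjugate addition of pyridine should let the alkene settle in the preferred geometry with the new benzoate trans to the formyl group, as in 3-alkoxy-2-substituted acroleins; the geometry is to be checked by NOE before use.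

**Step 4**
Reactants: 5 (Z)-2,3-bis(benzoyloxy)acrylaldehyde; 6 (1E,3E)-buta-1,3-diene-1,4-diyl diacetate
Product: 7 1β,6β-bis(benzoyloxy)-2α,5α-diacetoxycyclohex-3-ene-1α-carbaldehyde
Conditions: (S)-tetrahydro-1-(2-methylphenyl)-3,3-diphenyl-1H,3H-pyrrolo[1,2-c][1,3,2]oxazaborole·HN(SO2CF3)2 (20 mol%), diene in threefold excess, CH2Cl2, –40 → 0 °C
Reagents that add atoms: none
Why: Proposed new method: the protonated oxazaborolidine binds the formyl oxygen of 5 (boron anti to the C=C, formyl C–H···O contact to the ring oxygen) and lowers the LUMO of the s-trans enal enough to offset the donor effect of the β-benzoate, after which 6 adds across Cα=Cβ in one concerted, asynchronous, suprafacial [4+2] event forming C1–C2 and C5–C6. The closest known reaction types are oxazaborolidinium-catalysed enantioselective Diels–Alder reactions of 2-substituted acroleins and thermal all-cis cycloadditions of 6 with activated dienophiles; the new element is an enal carrying acyloxy groups at both Cα and Cβ under this catalysis. The cyclohexene ring, the only ring, closes by intermolecular [4+2] cycloaddition, and C3=C4 arises from the central bond of the diene. C2 and C5 come out cis because 6 is E,E, the C1 and C6 benzoates come out cis because 5 is Z, the formyl-endo transition state (secondary overlap of the bound C=O, no bridging methylene to force it exo) puts C7 on the face of the two acetoxy groups, and the absolute sense comes from the catalyst phenyl group covering one enal face so that the diene adds to the Cα-Re/Cβ-Re face. The step needs endo/exo and facial selectivity but no regiocontrol, because the two ends of 6 are equivalent. A Lewis acid is chosen over a chiral primary amine because an amine would attack the vinylogous anhydride 5 at Cβ or at a benzoyl group and be consumed.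

**Step 5**
Reactants: 7 1β,6β-bis(benzoyloxy)-2α,5α-diacetoxycyclohex-3-ene-1α-carbaldehyde
Product: 9 2α,5α-diacetoxy-6β-benzoyloxy-1α-(benzoyloxymethyl)cyclohex-3-en-1β-ol, via primary alcohol 8 (not isolated)
Conditions: NaBH4, THF/MeOH (5:1), –30 → 0 °C; AcOH quench
Reagents that add atoms: none
Why: Borohydride reduction of the non-enolisable aldehyde gives the primary alkoxide, which should attack the adjacent tertiary benzoate through a five-membered 2-phenyl-1,3-dioxolan-2-olate (1,2 O→O acyl migration, driven by the change from a crowded tertiary to a primary ester); C1 keeps its configuration because no bond to it is broken.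

**Step 6**
Reactants: 9 2α,5α-diacetoxy-6β-benzoyloxy-1α-(benzoyloxymethyl)cyclohex-3-en-1β-ol
Product: 10 6β-benzoyloxy-1α-(benzoyloxymethyl)cyclohex-3-ene-1β,2α,5α-triol
Conditions: HCl (1.25 M in MeOH), CH2Cl2, 0 °C → rt
Reagents that add atoms: none
Why: Acid-catalysed transesterification with methanol removes aliphatic acetates much faster than benzoates, and the acidic medium should suppress benzoyl migration to the freed hydroxyl groups; no stereocentre is touched.

**Step 7**
Reactants: 10 6β-benzoyloxy-1α-(benzoyloxymethyl)cyclohex-3-ene-1β,2α,5α-triol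
Product: 11 6β-benzoyloxy-1α-(benzoyloxymethyl)-5α-(triethylsilyloxy)cyclohex-3-ene-1β,2α-diol
Conditions: Et3SiCl (1.1 equiv), imidazole, CH2Cl2, –40 → –20 °C
Reagents that add atoms: chlorotriethylsilane, CC[Si](Cl)(CC)CC
Why: Silylation with a trialkylsilyl chloride and imidazole follows steric access, so the C5 hydroxyl (next to a CH) should react ahead of the C2 hydroxyl (next to the fully substituted C1) and the tertiary C1 hydroxyl.

**Step 8**
Reactants: 11 6β-benzoyloxy-1α-(benzoyloxymethyl)-5α-(triethylsilyloxy)cyclohex-3-ene-1β,2α-diol
Product: 12 1β,2β-epoxy-6β-benzoyloxy-1α-(benzoyloxymethyl)-5α-(triethylsilyloxy)cyclohex-3-ene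
Conditions: PPh3, DIAD, THF, 0 °C → rt
Reagents that add atoms: none
Why: Mitsunobu cyclodehydration of a trans-1,2-diol: the secondary C2 oxygen is activated as the alkoxyphosphonium ion and displaced from the opposite face by the trans tertiary C1 oxygen (3-exo-tet, inversion at C2, C1 retained), giving the β-epoxide.

**Step 9**
Reactants: 12 1β,2β-epoxy-6β-benzoyloxy-1α-(benzoyloxymethyl)-5α-(triethylsilyloxy)cyclohex-3-ene
Product: 14 [(1R,2R,5S,6R)-6-(benzoyloxy)-2-chloro-1,5-dihydroxycyclohex-3-en-1-yl]methyl benzoate (CNP0326102.1), via silyl chlorohydrin 13 (not isolated)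
Conditions: conc. aq. HCl, THF, 0 °C → rt
Reagents that add atoms: hydrogen chloride, Cl
Why: The protonated vinyl epoxide should open by SN2 attack of chloride at the allylic C2 anti to the C–O bond (trans-diaxial opening; C1 is tertiary and flanked by electron-withdrawing groups), which inverts C2 a second time to give 2α-Cl and 1β-OH, and the aqueous acid then hydrolyses the triethylsilyl ether.

**Compound list**

1 | penta-1,4-dien-3-ol | C=CC(O)C=C | starting material
2 | benzoyl chloride | O=C(Cl)c1ccccc1 | starting material
3 | penta-1,4-dien-3-yl benzoate | C=CC(OC(=O)c1ccccc1)C=C | intermediate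
4 | 2-(benzoyloxy)malonaldehyde (enolised in solution) | O=CC(OC(=O)c1ccccc1)C=O | intermediate
5 | (Z)-2,3-bis(benzoyloxy)acrylaldehyde | O=C/C(OC(=O)c1ccccc1)=C/OC(=O)c1ccccc1 | intermediate
6 | (1E,3E)-buta-1,3-diene-1,4-diyl diacetate | CC(=O)O/C=C/C=C/OC(C)=O | starting material
7 | 1β,6β-bis(benzoyloxy)-2α,5α-diacetoxycyclohex-3-ene-1α-carbaldehyde | O=C[C@]1(OC(=O)c2ccccc2)[C@H](OC(C)=O)C=C[C@H](OC(C)=O)[C@H]1OC(=O)c1ccccc1 | intermediate
8 | [1β,6β-bis(benzoyloxy)-2α,5α-diacetoxycyclohex-3-en-1α-yl]methanol | OC[C@]1(OC(=O)c2ccccc2)[C@H](OC(C)=O)C=C[C@H](OC(C)=O)[C@H]1OC(=O)c1ccccc1 | intermediate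
9 | 2α,5α-diacetoxy-6β-benzoyloxy-1α-(benzoyloxymethyl)cyclohex-3-en-1β-ol | O=C(OC[C@]1(O)[C@H](OC(C)=O)C=C[C@H](OC(C)=O)[C@H]1OC(=O)c1ccccc1)c1ccccc1 | intermediate
10 | 6β-benzoyloxy-1α-(benzoyloxymethyl)cyclohex-3-ene-1β,2α,5α-triol | O=C(OC[C@]1(O)[C@H](O)C=C[C@H](O)[C@H]1OC(=O)c1ccccc1)c1ccccc1 | intermediate
11 | 6β-benzoyloxy-1α-(benzoyloxymethyl)-5α-(triethylsilyloxy)cyclohex-3-ene-1β,2α-diol | O=C(OC[C@]1(O)[C@H](O)C=C[C@H](O[Si](CC)(CC)CC)[C@H]1OC(=O)c1ccccc1)c1ccccc1 | intermediate
12 | 1β,2β-epoxy-6β-benzoyloxy-1α-(benzoyloxymethyl)-5α-(triethylsilyloxy)cyclohex-3-ene | O=C(OC[C@]12O[C@H]1C=C[C@H](O[Si](CC)(CC)CC)[C@H]2OC(=O)c1ccccc1)c1ccccc1 | intermediate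
13 | 6β-benzoyloxy-1α-(benzoyloxymethyl)-2α-chloro-5α-(triethylsilyloxy)cyclohex-3-en-1β-ol | O=C(OC[C@]1(O)[C@H](Cl)C=C[C@H](O[Si](CC)(CC)CC)[C@H]1OC(=O)c1ccccc1)c1ccccc1 | intermediate
14 | [(1R,2R,5S,6R)-6-(benzoyloxy)-2-chloro-1,5-dihydroxycyclohex-3-en-1-yl]methyl benzoate | O=C(OC[C@]1(O)[C@H](Cl)C=C[C@H](O)[C@H]1OC(=O)c1ccccc1)c1ccccc1 | target

**Step count and risks**

Total step count: 9. Longest linear sequence: 9 steps (1 → 14); diene 6 is purchased.

Steps most likely to fail:

1. Step 4 (the proposed catalysed cycloaddition). The push–pull enal may react too slowly, a stepwise conjugate addition may expel benzoate instead of closing the ring, or material may leak through the exo orientation or the wrong enal face. The fallback uses known chemistry and sets out from 5 and 6. These are combined without a chiral catalyst in an uncatalysed thermal Diels–Alder reaction (neat or in toluene, 90–110 °C, with 2,6-di-tert-butyl-4-methylphenol as radical inhibitor, or at 10–12 kbar at room temperature), the reaction mode established for 6 with activated dienophiles. This should give the formyl-endo adduct as a racemate, that is 7 together with its mirror image, the enantiomeric adduct F1. Preparative chromatography on a chiral stationary phase (amylose tris(3,5-dimethylphenylcarbamate)) separates the two, and the route is rejoined at 7.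

2. Step 5 (reduction with benzoyl shift). An acetyl group may be transferred from the C2 oxygen to the new primary alkoxide through a six-membered pathway in competition with the benzoyl shift, and acetates may be partly lost by methanolysis. The fallback sets out from 7 and reorders the events so that no acetate is present when the shift occurs. Reduction with NaBH4/CeCl3·7H2O in MeOH/THF at –78 °C with a cold AcOH quench should allow isolation of primary alcohol 8 without acyl transfer. Acidic methanolysis (HCl in MeOH, as in step 6) then removes both acetates while the tertiary benzoate stays in place, giving 1β,6β-bis(benzoyloxy)-1α-(hydroxymethyl)cyclohex-3-ene-2α,5α-diol F2. Catalytic 1,8-diazabicyclo[5.4.0]undec-7-ene in CH2Cl2 at 0 °C finally moves the tertiary benzoate to the primary C7 oxygen, the only favourable 1,2-shift left, and the route is rejoined at 10.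

3. Step 7 (monosilylation). Silylation may occur at the C2 hydroxyl or twice, through poor site selectivity. The fallback sets out from 10 and drops the protecting group. Triol 10 is treated directly with PPh3/DIAD in THF at 0 °C; only the vicinal trans-diol can form a cyclic dioxaphosphorane and collapse to an epoxide, while the isolated C5 hydroxyl has no partner for displacement. This should give 1β,2β-epoxy-6β-benzoyloxy-1α-(benzoyloxymethyl)cyclohex-3-en-5α-ol F3. Opening with conc. aq. HCl in THF at 0 °C, as in step 9, then gives the target directly, and the route is rejoined at 14.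

**Further compounds**

F1 | step 4 | 1α,6α-bis(benzoyloxy)-2β,5β-diacetoxycyclohex-3-ene-1β-carbaldehyde (enantiomer of 7) | O=C[C@@]1(OC(=O)c2ccccc2)[C@@H](OC(C)=O)C=C[C@@H](OC(C)=O)[C@@H]1OC(=O)c1ccccc1
F2 | step 5 | 1β,6β-bis(benzoyloxy)-1α-(hydroxymethyl)cyclohex-3-ene-2α,5α-diol | OC[C@]1(OC(=O)c2ccccc2)[C@H](O)C=C[C@H](O)[C@H]1OC(=O)c1ccccc1
F3 | step 7 | 1β,2β-epoxy-6β-benzoyloxy-1α-(benzoyloxymethyl)cyclohex-3-en-5α-ol | O=C(OC[C@]12O[C@H]1C=C[C@H](O)[C@H]2OC(=O)c1ccccc1)c1ccccc1
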